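**Strategy.** The route rests on cutting the dihydrofuran ring at C2. This carbon carries the guaiacyl ring A and O1 and sits next to C3, so it is introduced as the carbanionic carbon of a benzylic sulfonium ylide. Ring B, O1 and C3 come as an o-quinone methide, released by base from an ortho-(1-tosylalkyl)phenol made from eugenol. One operation forms C2–C3 and O1–C2, closes the five-membered ring and sets both stereocentres: trans by the addition geometry, 2R,3S by a twofold-symmetric (2R,5R)-thiolane on sulfur. The allyl group is then hydroborated, the alcohol esterified with ferulic acid and the two silyl ethers removed.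

Key step: step 9

Remarks on the chemistry:
- The diol and the sulfone made from eugenol are racemic at the benzylic carbon; this carbon becomes the planar methide carbon in the key step, so its configuration is irrelevant.
- The sense of induction in the key step is assigned by analogy with benzylidene transfer from the same thiolane to aldehydes. Should it prove opposite, the enantiomeric thiolane, made identically from (2R,5R)-hexane-2,5-diol, would be used.
- The sulfonium salt carries triflate as counter-ion, because a fluoride-releasing anion such as BF4− could attack the two silyl ethers under basic conditions. The phenol of ring A carries the robust TIPS group.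

Step 1
Reactants: 1 eugenol (4-allyl-2-methoxyphenol); 2 (tert-butyldimethylsilyloxy)acetaldehyde
Product: 4 rac-4-allyl-2-[2-(tert-butyldimethylsilyloxy)-1-hydroxyethyl]-6-methoxyphenol, via bromomagnesium phenoxide 3 (not isolated)
Conditions: EtMgBr (1.0 equiv), Et2O, 0 °C; solvent exchanged for CH2Cl2; 2 (1.2 equiv), rt; then H2O
Reagents that add atoms: none
Why: The bromomagnesium phenoxide binds the aldehyde at magnesium and delivers it through a cyclic chelate to the only unsubstituted ortho carbon (the para position holds the allyl group), an ortho-specific phenoxide hydroxyalkylation of the Friedel–Crafts/aldol type that is favoured for α-oxygenated aldehydes; the new carbinol carbon is racemic and loses its configuration in step 9.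

Step 2
Reactants: 4 rac-4-allyl-2-[2-(tert-butyldimethylsilyloxy)-1-hydroxyethyl]-6-methoxyphenol
Product: 5 rac-4-allyl-2-[2-(tert-butyldimethylsilyloxy)-1-(p-tolylsulfonyl)ethyl]-6-methoxyphenol
Conditions: p-TolSO2H (1.5 equiv, freshly liberated from its sodium salt), CH2Cl2, 0 °C to rt
Reagents that add atoms: p-toluenesulfinic acid, Cc1ccc(cc1)S(=O)O
Why: Acid-mediated SN1-type substitution of an ortho-hydroxybenzylic alcohol, in which the phenol assists ionisation to a protonated o-quinone methide that the soft sulfinate captures at sulfur; p-toluenesulfinic acid in a non-nucleophilic solvent should be mild enough to spare the primary TBS ether and the allyl group.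

Step 3
Reactants: 6 (2S,5S)-hexane-2,5-diol
Product: 7 (2S,5S)-hexane-2,5-diyl dimethanesulfonate
Conditions: MsCl (2.4 equiv), Et3N (3 equiv), CH2Cl2, −20 to 0 °C
Reagents that add atoms: methanesulfonyl chloride, CS(=O)(=O)Cl
Why: Mesylation (O-sulfonylation of alcohols) takes place at oxygen, so both carbinol carbons keep their S configuration.

Step 4
Reactants: 7 (2S,5S)-hexane-2,5-diyl dimethanesulfonate
Product: 8 (2R,5R)-2,5-dimethylthiolane
Conditions: Na2S·9H2O, DMSO, rt; distillation
Reagents that add atoms: sodium sulfide, [Na+].[Na+].[S-2]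
Why: Twofold SN2 substitution by sulfide (intermolecular, then 5-exo-tet ring closure) inverts both carbons and so turns the (2S,5S)-dimesylate into the (2R,5R)-thiolane.

Step 5
Reactants: 9 vanillin
Product: 10 3-methoxy-4-(triisopropylsilyloxy)benzaldehyde
Conditions: TIPSCl, imidazole, DMF, rt
Reagents that add atoms: triisopropylsilyl chloride, CC(C)[Si](Cl)(C(C)C)C(C)C
Why: Imidazole-promoted silylation of the phenol; the bulky TIPS ether is chosen to survive hydride, bromination and carbonate base.

Step 6
Reactants: 10 3-methoxy-4-(triisopropylsilyloxy)benzaldehyde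
Product: 11 [3-methoxy-4-(triisopropylsilyloxy)phenyl]methanol
Conditions: NaBH4, EtOH/THF, 0 °C
Reagents that add atoms: none
Why: Hydride reduction of the aryl aldehyde to the benzylic alcohol by NaBH4, which should leave the aryl silyl ether intact at low temperature.

Step 7
Reactants: 11 [3-methoxy-4-(triisopropylsilyloxy)phenyl]methanol
Product: 12 4-(bromomethyl)-2-methoxy-1-(triisopropylsilyloxy)benzene
Conditions: CBr4, PPh3, CH2Cl2, 0 °C; used promptly
Reagents that add atoms: carbon tetrabromide, BrC(Br)(Br)Br
Why: Appel bromination converts the benzylic alcohol under neutral conditions, avoiding the HBr that could cleave the silyl ether or ionise the electron-rich benzylic position.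

Step 8
Reactants: 12 4-(bromomethyl)-2-methoxy-1-(triisopropylsilyloxy)benzene; 8 (2R,5R)-2,5-dimethylthiolane
Product: 13 (2R,5R)-1-[3-methoxy-4-(triisopropylsilyloxy)benzyl]-2,5-dimethylthiolanium trifluoromethanesulfonate
Conditions: 8 (1.2 equiv), NaOSO2CF3 (1.5 equiv), acetone, rt, dark
Reagents that add atoms: sodium trifluoromethanesulfonate, [Na+].[O-]S(=O)(=O)C(F)(F)F
Why: S-Alkylation of the sulfide by the benzylic bromide (SN2), with precipitation of NaBr driving anion exchange to the non-nucleophilic triflate; the twofold axis of the thiolane makes both sulfur lone pairs equivalent, so a single sulfonium salt forms and sulfur is not a stereocentre.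

Step 9
Reactants: 5 rac-4-allyl-2-[2-(tert-butyldimethylsilyloxy)-1-(p-tolylsulfonyl)ethyl]-6-methoxyphenol; 13 (2R,5R)-1-[3-methoxy-4-(triisopropylsilyloxy)benzyl]-2,5-dimethylthiolanium trifluoromethanesulfonate
Product: 17 (2R,3S)-5-allyl-3-[(tert-butyldimethylsilyloxy)methyl]-7-methoxy-2-[3-methoxy-4-(triisopropylsilyloxy)phenyl]-2,3-dihydrobenzofuran, via o-quinone methide 14 (not isolated), via sulfonium ylide 15 (not isolated), via phenoxide betaine 16 (not isolated)
Conditions: 13 (1.5 equiv), Cs2CO3 (3 equiv), MeCN, 0 °C to rt; 5 added slowly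
Reagents that add atoms: none
Why: Cs2CO3 deprotonates the phenol of 5, whose phenoxide expels p-toluenesulfinate to give o-quinone methide 14, and also deprotonates 13 at the benzylic carbon to give ylide 15; the ylide carbon adds to the exocyclic methide carbon (C2–C3), ring B becomes aromatic again in betaine 16, and the phenoxide oxygen then displaces the thiolane from C2 with inversion (O1–C2). The closest known reaction type is the formal [4+1] annulation of sulfonium ylides with o-quinone methides generated from 2-(1-tosylalkyl)phenols by carbonate bases, together with benzylidene transfer from thiolanium salts of this kind in Corey–Chaykovsky-type epoxidation. The dihydrofuran ring closes in the 5-exo-tet mode. C2 is controlled by the (2R,5R)-thiolane: in the ylide the aryl group should point away from the sulfide ring and the methyl group on the same side as the ylide carbon should block one face, so that C–C bond formation on the open face followed by inversion leads to 2R, the sense expected by analogy with benzylidene transfer from this sulfide to aldehydes. C3 is set in the same, practically irreversible C–C bond formation by the mutual orientation of the two partners, the aryl group and the CH2OTBS group avoiding each other so that the anti betaine and from it the trans (2R,3S) ring should result; should the C2–S bond ionise before closure, closure under the influence of C3 would still favour trans. The step needs face selectivity at the ylide carbon, trans selectivity and capture of the methide faster than its tautomerisation or dimerisation; these rest on the twofold symmetry of the sulfide (one salt, one ylide environment), on the size of the two substituents, and on an excess of the salt together with reversible re-addition of sulfinate, which keeps the concentration of free methide low.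

Step 10
Reactants: 17 (2R,3S)-5-allyl-3-[(tert-butyldimethylsilyloxy)methyl]-7-methoxy-2-[3-methoxy-4-(triisopropylsilyloxy)phenyl]-2,3-dihydrobenzofuran
Product: 19 3-[(2R,3S)-3-[(tert-butyldimethylsilyloxy)methyl]-7-methoxy-2-[3-methoxy-4-(triisopropylsilyloxy)phenyl]-2,3-dihydrobenzofuran-5-yl]propan-1-ol, via alkylborane 18 (not isolated)
Conditions: 9-BBN (1.5 equiv), THF, 0 °C to rt; then NaBO3·4H2O, H2O, rt
Reagents that add atoms: sodium perborate tetrahydrate, [Na+].[O-]OB=O.O.O.O.O
Why: Hydroboration–oxidation: the bulky 9-BBN adds boron to the terminal carbon of the monosubstituted alkene, and perborate, a mild oxidant that should spare the aryl silyl ether, replaces boron by hydroxyl; C2 and C3 are not touched.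

Step 11
Reactants: 19 3-[(2R,3S)-3-[(tert-butyldimethylsilyloxy)methyl]-7-methoxy-2-[3-methoxy-4-(triisopropylsilyloxy)phenyl]-2,3-dihydrobenzofuran-5-yl]propan-1-ol; 20 ferulic acid ((E)-3-(4-hydroxy-3-methoxyphenyl)prop-2-enoic acid)
Product: 21 3-[(2R,3S)-3-[(tert-butyldimethylsilyloxy)methyl]-7-methoxy-2-[3-methoxy-4-(triisopropylsilyloxy)phenyl]-2,3-dihydrobenzofuran-5-yl]propyl (E)-3-(4-hydroxy-3-methoxyphenyl)prop-2-enoate
Conditions: 20 (1.3 equiv), PPh3, DIAD, THF, 0 °C to rt
Reagents that add atoms: none
Why: Mitsunobu esterification: the carboxylic acid, far more acidic than the phenol, is the pronucleophile that displaces the activated primary alcohol, so the phenol of ferulic acid needs no protection and the E alkene is untouched.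

Step 12
Reactants: 21 3-[(2R,3S)-3-[(tert-butyldimethylsilyloxy)methyl]-7-methoxy-2-[3-methoxy-4-(triisopropylsilyloxy)phenyl]-2,3-dihydrobenzofuran-5-yl]propyl (E)-3-(4-hydroxy-3-methoxyphenyl)prop-2-enoate
Product: 22 3-[(2R,3S)-2-(4-hydroxy-3-methoxyphenyl)-3-(hydroxymethyl)-7-methoxy-2,3-dihydrobenzofuran-5-yl]propyl (E)-3-(4-hydroxy-3-methoxyphenyl)prop-2-enoate (CNP0149450.1)
Conditions: TBAF (3 equiv), AcOH (3 equiv), THF, 0 °C to rt
Reagents that add atoms: none
Why: Fluoride-mediated desilylation cleaves the primary TBS ether and the aryl TIPS ether, and the acetic acid buffer keeps the liberated phenols protonated so that neither the ester nor the benzylic C2–O1 bond (through a p-quinone methide) is endangered.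

**Compound list**

1 | eugenol (4-allyl-2-methoxyphenol) | C=CCc1ccc(O)c(OC)c1 | starting material
2 | (tert-butyldimethylsilyloxy)acetaldehyde | O=CCO[Si](C)(C)C(C)(C)C | starting material
3 | bromomagnesium 4-allyl-2-methoxyphenoxide | C=CCc1ccc(O[Mg]Br)c(OC)c1 | intermediate
4 | rac-4-allyl-2-[2-(tert-butyldimethylsilyloxy)-1-hydroxyethyl]-6-methoxyphenol | C=CCc1cc(OC)c(O)c(c1)C(O)CO[Si](C)(C)C(C)(C)C | intermediate
5 | rac-4-allyl-2-[2-(tert-butyldimethylsilyloxy)-1-(p-tolylsulfonyl)ethyl]-6-methoxyphenol | C=CCc1cc(OC)c(O)c(c1)C(CO[Si](C)(C)C(C)(C)C)S(=O)(=O)c1ccc(C)cc1 | intermediate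
6 | (2S,5S)-hexane-2,5-diol | C[C@H](O)CC[C@H](C)O | starting material
7 | (2S,5S)-hexane-2,5-diyl dimethanesulfonate | C[C@H](OS(C)(=O)=O)CC[C@H](C)OS(C)(=O)=O | intermediate
8 | (2R,5R)-2,5-dimethylthiolane | C[C@@H]1CC[C@@H](C)S1 | intermediate
9 | vanillin (4-hydroxy-3-methoxybenzaldehyde) | COc1cc(C=O)ccc1O | starting material
10 | 3-methoxy-4-(triisopropylsilyloxy)benzaldehyde | COc1cc(C=O)ccc1O[Si](C(C)C)(C(C)C)C(C)C | intermediate
11 | [3-methoxy-4-(triisopropylsilyloxy)phenyl]methanol | COc1cc(CO)ccc1O[Si](C(C)C)(C(C)C)C(C)C | intermediate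
12 | 4-(bromomethyl)-2-methoxy-1-(triisopropylsilyloxy)benzene | COc1cc(CBr)ccc1O[Si](C(C)C)(C(C)C)C(C)C | intermediate
13 | (2R,5R)-1-[3-methoxy-4-(triisopropylsilyloxy)benzyl]-2,5-dimethylthiolanium trifluoromethanesulfonate | C[C@@H]1CC[C@@H](C)[S+]1Cc1ccc(O[Si](C(C)C)(C(C)C)C(C)C)c(OC)c1.[O-]S(=O)(=O)C(F)(F)F | intermediate
14 | (E)-4-allyl-6-[2-(tert-butyldimethylsilyloxy)ethylidene]-2-methoxycyclohexa-2,4-dien-1-one (o-quinone methide) | CC(C)(C)[Si](C)(C)OC/C=C1\C=C(CC=C)C=C(OC)C1=O | intermediate
15 | (2R,5R)-2,5-dimethylthiolanium [3-methoxy-4-(triisopropylsilyloxy)phenyl]methylide | C[C@@H]1CC[C@@H](C)[S+]1[CH-]c1ccc(O[Si](C(C)C)(C(C)C)C(C)C)c(OC)c1 | intermediate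
16 | anti phenoxide betaine: 4-allyl-6-methoxyphenoxide bearing at its ortho carbon a (1S,2S)-1-[(tert-butyldimethylsilyloxy)methyl]-2-[3-methoxy-4-(triisopropylsilyloxy)phenyl]-2-[(2R,5R)-2,5-dimethylthiolanium-1-yl]ethyl group | C[C@@H]1CC[C@@H](C)[S+]1[C@H](c1ccc(O[Si](C(C)C)(C(C)C)C(C)C)c(OC)c1)[C@H](CO[Si](C)(C)C(C)(C)C)c1cc(CC=C)cc(OC)c1[O-] | intermediate
17 | (2R,3S)-5-allyl-3-[(tert-butyldimethylsilyloxy)methyl]-7-methoxy-2-[3-methoxy-4-(triisopropylsilyloxy)phenyl]-2,3-dihydrobenzofuran (trans) | C=CCc1cc(OC)c2c(c1)[C@@H](CO[Si](C)(C)C(C)(C)C)[C@H](c1ccc(O[Si](C(C)C)(C(C)C)C(C)C)c(OC)c1)O2 | intermediate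
18 | 9-{3-[(2R,3S)-3-[(tert-butyldimethylsilyloxy)methyl]-7-methoxy-2-[3-methoxy-4-(triisopropylsilyloxy)phenyl]-2,3-dihydrobenzofuran-5-yl]propyl}-9-borabicyclo[3.3.1]nonane | C1CC2CCCC(C1)B2CCCc1cc(OC)c2c(c1)[C@@H](CO[Si](C)(C)C(C)(C)C)[C@H](c1ccc(O[Si](C(C)C)(C(C)C)C(C)C)c(OC)c1)O2 | intermediate
19 | 3-[(2R,3S)-3-[(tert-butyldimethylsilyloxy)methyl]-7-methoxy-2-[3-methoxy-4-(triisopropylsilyloxy)phenyl]-2,3-dihydrobenzofuran-5-yl]propan-1-ol | OCCCc1cc(OC)c2c(c1)[C@@H](CO[Si](C)(C)C(C)(C)C)[C@H](c1ccc(O[Si](C(C)C)(C(C)C)C(C)C)c(OC)c1)O2 | intermediate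
20 | ferulic acid ((E)-3-(4-hydroxy-3-methoxyphenyl)prop-2-enoic acid) | COc1cc(/C=C/C(=O)O)ccc1O | starting material
21 | 3-[(2R,3S)-3-[(tert-butyldimethylsilyloxy)methyl]-7-methoxy-2-[3-methoxy-4-(triisopropylsilyloxy)phenyl]-2,3-dihydrobenzofuran-5-yl]propyl (E)-3-(4-hydroxy-3-methoxyphenyl)prop-2-enoate | COc1cc(/C=C/C(=O)OCCCc2cc(OC)c3c(c2)[C@@H](CO[Si](C)(C)C(C)(C)C)[C@H](c2ccc(O[Si](C(C)C)(C(C)C)C(C)C)c(OC)c2)O3)ccc1O | intermediate
22 | 3-[(2R,3S)-2-(4-hydroxy-3-methoxyphenyl)-3-(hydroxymethyl)-7-methoxy-2,3-dihydrobenzofuran-5-yl]propyl (E)-3-(4-hydroxy-3-methoxyphenyl)prop-2-enoate | COc1cc(/C=C/C(=O)OCCCc2cc(OC)c3c(c2)[C@@H](CO)[C@H](c2ccc(O)c(OC)c2)O3)ccc1O | target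

**Step count.** Total: 12 steps. Longest linear sequence: 8 steps (9 → 10 → 11 → 12 → 13 → 17 → 19 → 21 → 22).

**Steps most likely to fail**

Step 9. Face discrimination at the ylide carbon may be incomplete, or the transient methide may tautomerise to a vinyl phenol or oligomerise before the hindered chiral ylide captures it; either would lower the enantiomeric purity or the conversion. The fallback sets out from 12 and 5 and returns at 17. Bromide 12 alkylates tetrahydrothiophene (NaOSO2CF3, acetone, rt) to give the achiral salt 1-[3-methoxy-4-(triisopropylsilyloxy)benzyl]thiolanium trifluoromethanesulfonate F1. Its less hindered ylide should capture the methide from 5 under the same carbonate conditions and give the racemic trans-5-allyl-3-[(tert-butyldimethylsilyloxy)methyl]-7-methoxy-2-[3-methoxy-4-(triisopropylsilyloxy)phenyl]-2,3-dihydrobenzofuran F2. Preparative chromatography on a chiral stationary phase then separates the enantiomers and delivers the (2R,3S) isomer 17. The absolute configuration is thus secured by resolution and no longer by the sulfide.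

Step 1. The chelated aldehyde may add sluggishly, the benzylic alkoxide may condense with a second phenoxide to a diarylethane, or the silyl group may migrate from the primary to the benzylic oxygen. The fallback sets out from 1 and 2 and returns at 4. The two are condensed on a boron template (PhB(OH)2, catalytic propionic acid, toluene, reflux with removal of water) to rac-6-allyl-4-[(tert-butyldimethylsilyloxy)methyl]-8-methoxy-2-phenyl-4H-1,3,2-benzodioxaborinine F3, in which boron ties phenol oxygen and aldehyde together and forces ortho attack without a basic alkoxide. Transesterification with propane-1,3-diol (THF, rt) then releases diol 4.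

Step 2. Ionisation of the alcohol is slowed by the β-oxygen, and during a long exposure to acid the primary TBS ether may be lost. The fallback sets out from 4 and returns at 5, and accepts the loss of the silyl group. Compound 4 is treated with p-TolSO2Na and 2 M aqueous HCl in THF at rt, which should remove the silyl ether and install the sulfone, giving rac-4-allyl-2-[2-hydroxy-1-(p-tolylsulfonyl)ethyl]-6-methoxyphenol F4. TBSCl (1.05 equiv) and imidazole in CH2Cl2 at 0 °C then silylate the unhindered primary alcohol in preference to the doubly ortho-substituted, hydrogen-bonded phenol, giving 5.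

**Further compounds**

F1 | step 9 | 1-[3-methoxy-4-(triisopropylsilyloxy)benzyl]thiolanium trifluoromethanesulfonate | COc1cc(C[S+]2CCCC2)ccc1O[Si](C(C)C)(C(C)C)C(C)C.[O-]S(=O)(=O)C(F)(F)F
F2 | step 9 | racemic trans-5-allyl-3-[(tert-butyldimethylsilyloxy)methyl]-7-methoxy-2-[3-methoxy-4-(triisopropylsilyloxy)phenyl]-2,3-dihydrobenzofuran (1:1 mixture of the 2R,3S and 2S,3R enantiomers) | C=CCc1cc(OC)c2c(c1)[C@@H](CO[Si](C)(C)C(C)(C)C)[C@H](c1ccc(O[Si](C(C)C)(C(C)C)C(C)C)c(OC)c1)O2.C=CCc1cc(OC)c2c(c1)[C@H](CO[Si](C)(C)C(C)(C)C)[C@@H](c1ccc(O[Si](C(C)C)(C(C)C)C(C)C)c(OC)c1)O2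
F3 | step 1 | rac-6-allyl-4-[(tert-butyldimethylsilyloxy)methyl]-8-methoxy-2-phenyl-4H-1,3,2-benzodioxaborinine | C=CCc1cc(OC)c2OB(c3ccccc3)OC(CO[Si](C)(C)C(C)(C)C)c2c1
F4 | step 2 | rac-4-allyl-2-[2-hydroxy-1-(p-tolylsulfonyl)ethyl]-6-methoxyphenol | C=CCc1cc(OC)c(O)c(c1)C(CO)S(=O)(=O)c1ccc(C)cc1
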